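## Analysis of the target

The target 20 is a 2H-chromene (ring atoms O1, C2, C3=C4, C4a, C5 to C8, C8a). Its benzo ring carries an acetyl group at C6 and a methoxy group at C8. C2 carries a methyl group and an oxymethyl arm that is esterified with (E)-ferulic acid 17.

C2 is the only stereocentre. It is fully substituted, bonded to O1, and has the R configuration. Apart from it, only the E geometry of the cinnamate has to be kept.

The sensitive functions are:
- the styrene-type C3=C4 bond, which makes the pyran ring prone to acid and to light- or heat-induced 6π ring opening to an ortho-quinone methide, a path that would scramble C2;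
- the enolisable aryl methyl ketone;
- the free phenol and the conjugated ester.

The difficulty lies in C2. It is a tetrasubstituted ether carbon whose two small carbon substituents, CH3 and CH2O, are hard for a catalyst to tell apart, and it sits in a ring whose double bond should appear late. The arene is 1,2,3,5-tetrasubstituted, with the ring oxygen flanked by the methoxy group and the carbon chain, so regiocontrol on the benzene ring is a second issue.

The route rests on one observation. O1, C2 and C3, with the two substituents on C2, are the oxygen, the quaternary carbon and the CH2 of a 2-methylglycidyl unit, which is available as (S)-2-methylglycidol 9. C4 and C8a are a benzylic carbon and the adjacent ring carbon of one arene. If that ring carbon bears fluorine and C4 bears sulfur, a carbanion–epoxide reaction followed by displacement of the fluorine joins the pieces at C3–C4 and O1–C8a.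

## Retrosynthetic reasoning

**Ester bond.** The first cut is the acyl–oxygen bond between the cinnamoyl carbonyl and the oxygen of the C2 oxymethyl arm. It divides target 20 into chromenyl alcohol 16 and ferulic acid 17, two halves of similar size, so the synthesis becomes convergent. An activated cinnamic acid with a free phenol would acylate itself, so 17 is carried as its phenol acetate 18 and the direct precursor of 20 is the acetate 19. An aryl acetate is far more electrophilic than the alkyl cinnamate and can be removed last by aminolysis. The forward reaction has to acylate a neopentyl-type primary alcohol; no bond to C2 is involved.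

**C3=C4 double bond.** The alkene is traced back to a C4–S bond and a C3–H bond. Alcohol 16 should arise from sulfoxide 15 by syn-elimination, and 15 from sulfide 14 by oxidation at sulfur. Placing the alkene late keeps the fragile 2H-chromene out of every acidic and strongly basic step. The sulfur is not an added burden, because it is the group that makes C4 nucleophilic in the ring-forming step. Only C3 carries β-hydrogens, so the elimination can go one way only, and it removes the uncontrolled C4 stereocentre.

**Protecting groups.** Sulfide 14 is the doubly deprotected form of chromane 13. The trityl ether and the dioxolane are both acid-labile, so one operation removes both. It is done while the pyran ring is still saturated, where C2–O1 is an ordinary tertiary alkyl aryl ether and not an allylic one, so ionisation at C2 is not a concern.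

**Key disconnection.** Chromane 13 is cut at C3–C4 and at O1–C8a into benzyl sulfide 8 and epoxide 10.
- These two cuts lift out O1–C2–C3 together with the methyl and oxymethyl groups as one intact unit, so the stereocentre is bought and not made. Any cut at O1–C2 would instead require an asymmetric construction of the quaternary carbon.
- One operation then forms two skeletal bonds and the pyran ring, and the C2–O bond of the epoxide is never broken.
- The forward reaction has to deprotonate only the benzylic carbon (via the lithio compound 11), open the epoxide at its CH2 (giving alkoxide 12), and displace the fluorine from C8a with the tertiary alkoxide.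
- The oxygen of the epoxide arm is protected as a trityl ether and not as a silyl ether. A silyl group next to the alkoxide of 12 could migrate from oxygen to oxygen, and it could be attacked by the fluoride anion that the ring closure releases. Either event would free the primary oxygen and open a path to a seven-membered ring.
- A sulfide and not a sulfone is used at C4, so that the C4–H of 12 stays less acidic than the alkoxide.

**Arene fragment.** Sulfide 8 is cut at the C–S bond into benzylic alcohol 5, activated in the flask as mesylate 7, and thiophenol 6. Alcohol 5 is cut at the aryl–CH2 bond. The carbon comes from a formyl group (aldehyde 4) placed on aryllithium 3, which is obtained by deprotonating ketal 2 beside the fluorine. Ketal 2 is the protected form of the commercial acetophenone 1, which already holds fluorine, methoxy and acetyl in the required 1,2,4 relationship. Only one carbon has to be added, at the most acidic ring position.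

**Epoxide fragment.** Epoxide 10 is the trityl ether of 9. This is a protection only, with no bond to the stereocentre touched.

## Alternatives that were turned down

**Alternative 1: benzene ring built last by alkyne cyclotrimerisation.**
- Disconnection: three bonds of the benzo ring, C4a–C8a, C5–C6 and C7–C8, so that the carbocycle and the pyran ring come from one [2+2+2] cycloaddition.
- Forward key step: a chiral diyne, in which a (Z)-enyne and a silyl-capped ynol ether hang from the tertiary carbinol carbon, is co-cyclised with a terminal acetylenic methyl ketone under Cp*RuCl(cod). The product would be (R)-1-[8-(benzyldimethylsilyl)-2-(tert-butyldimethylsilyloxymethyl)-2-methyl-2H-chromen-6-yl]ethanone A1.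
- For it: on bond economy it is stronger than the chosen route, with three C–C bonds and two rings in one catalytic step. It needs no substitution on an unactivated fluoroarene, and the stereocentre could come from the same chiral pool.
- Against it: whether the acetyl group lands on C6 or C7 depends on the orientation in which the monoalkyne enters the ruthenacycle, which the structure does not fix. The ynol ether of a tertiary alcohol is hard to make and fragments readily to a ketene and an alkene by a retro-ene path. The silicon at C8 of A1 must still be turned into the methoxy group by aryl–silicon oxidation and methylation, in the presence of a ketone and the chromene.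
- Comparison: the chosen route gives up the one-step complexity gain but takes the arene with all three substituents already in place, so no regiochemical question arises on the ring and the endgame is shorter.

**Alternative 2: temporary C3 stereocentre and silicon-tethered methyl C–H silylation.**
- Disconnection: the C–O bond of the C2 oxymethyl arm is traced to a C–H bond of one methyl group of a 2,2-dimethylchromane.
- Forward key step: a hydridosilyl ether on an enantioenriched C3 hydroxyl is cyclised onto one methyl group by C–H silylation with [Ir(cod)OMe]2 and a phenanthroline ligand. The product would be the oxasilolane A2, a 2,2-diethyl-1,2-oxasilolane fused across C2–C3 of 8-methoxy-2-methyl-6-(2-methyl-1,3-dioxolan-2-yl)chromane.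
- For it: the gem-dimethyl chromane is very easy to reach from a phenol, no fluoroarene is needed, and chirality has a catalytic origin. On these points it is as strong as or stronger than the chosen route.
- Against it: the final configuration at C2 depends on discrimination between two diastereotopic methyl groups, both of which lie gauche to the C3–O bond in a half-chair and can reach the silicon. After the key step the C–Si bond must be oxidised, the primary and secondary hydroxyls told apart, the C3 oxygen removed and the C3=C4 bond installed. A stereocentre is built only to be destroyed, and the sequence is much longer.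
- Comparison: the chosen route offers a C2 configuration that does not rest on any selectivity, and about half the step count.

**Alternative 3: amine-catalysed oxa-Michael and aldol chromene annulation.**
- Disconnection: O1–C2 and C3=C4.
- Forward key step: an ortho-hydroxy aryl aldehyde and a β,β-disubstituted enal are joined under a diarylprolinol silyl ether and an acid cocatalyst. The product would be (R)-6-acetyl-2-(tert-butyldimethylsilyloxymethyl)-8-methoxy-2-methyl-2H-chromene-3-carbaldehyde A3.
- For it: it is the shortest ring construction of all. It is catalytic, the C3=C4 bond is formed directly, and the phenol partner is cheap. On step count to the ring it is stronger than the chosen route.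
- Against it: the oxa-Michael addition has to create a fully substituted C2 from a β,β-disubstituted iminium ion, which forms slowly and adds reversibly. The catalyst must distinguish CH3 from CH2OSi, two groups of similar size, so high enantioselectivity is not to be expected on structural grounds. The phenol is deactivated by the para acetyl group, and the free methyl ketone can engage the amine. A3 also carries a formyl group at C3 that the target lacks, and its removal by decarbonylation puts thermal stress on the chromene.
- Comparison: the chosen route is longer up to the ring but takes C2 from an enantiopure epoxide and introduces no surplus carbon.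

Key step: step 5

Assumption: (S)-2-methylglycidol 9 is taken as a commercial material of high enantiomeric purity.

## Route

Step 1
Reactants: 1 1-(4-fluoro-3-methoxyphenyl)ethanone (4'-fluoro-3'-methoxyacetophenone)
Product: 2 2-(4-fluoro-3-methoxyphenyl)-2-methyl-1,3-dioxolane
Conditions: ethylene glycol, TsOH·H2O (cat.), PhMe, reflux, Dean–Stark
Reagents that add atoms: ethylene glycol, OCCO
Why: Acid-catalysed ketalisation with azeotropic removal of water masks the acetyl group for the three organolithium operations ahead; the aryl fluoride and the methyl ether are inert.

Step 2
Reactants: 2 2-(4-fluoro-3-methoxyphenyl)-2-methyl-1,3-dioxolane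
Product: 5 [2-fluoro-3-methoxy-5-(2-methyl-1,3-dioxolan-2-yl)phenyl]methanol, via aryllithium 3 (not isolated), via aldehyde 4 (not isolated)
Conditions: n-BuLi, PMDTA, THF, −78 °C; DMF, −78 → 0 °C; then MeOH, NaBH4, 0 °C
Reagents that add atoms: N,N-dimethylformamide (DMF), CN(C)C=O
Why: Directed ortho-metalation under acidity control: n-BuLi saturated with PMDTA should remove the proton beside fluorine, the most acidic ring C–H, and not the hindered proton between the methoxy group and the ketal-bearing carbon. The aryllithium is kept at −78 °C so that LiF is not lost, and formylation with DMF and borohydride reduction in the same flask are standard.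

Step 3
Reactants: 5 [2-fluoro-3-methoxy-5-(2-methyl-1,3-dioxolan-2-yl)phenyl]methanol; 6 thiophenol
Product: 8 2-[4-fluoro-3-methoxy-5-(phenylsulfanylmethyl)phenyl]-2-methyl-1,3-dioxolane, via benzylic mesylate 7 (not isolated)
Conditions: MsCl, Et3N, CH2Cl2, 0 °C; then PhSH, Et3N, 0 °C → rt
Reagents that add atoms: none
Why: Mesylation followed by SN2 displacement at a primary benzylic carbon by the soft, weakly basic thiolate; the basic medium leaves the ketal intact, and the unactivated aryl fluoride does not react with thiolate.

Step 4
Reactants: 9 (S)-2-methylglycidol, (S)-(2-methyloxiran-2-yl)methanol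
Product: 10 (R)-2-methyl-2-[(triphenylmethoxy)methyl]oxirane
Conditions: TrCl, Et3N, DMAP (cat.), CH2Cl2, 0 °C → rt
Reagents that add atoms: trityl chloride (chlorotriphenylmethane), ClC(c1ccccc1)(c1ccccc1)c1ccccc1
Why: Tritylation of the primary alcohol under mild amine base, which does not open the epoxide; no bond to the stereocentre is touched, and the descriptor changes from S to R only because the CIP priorities of the two CH2 groups swap.

Step 5
Reactants: 8 2-[4-fluoro-3-methoxy-5-(phenylsulfanylmethyl)phenyl]-2-methyl-1,3-dioxolane; 10 (R)-2-methyl-2-[(triphenylmethoxy)methyl]oxirane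
Product: 13 (2R)-8-methoxy-2-methyl-6-(2-methyl-1,3-dioxolan-2-yl)-4-(phenylsulfanyl)-2-[(triphenylmethoxy)methyl]chromane (both C4 epimers), via lithiated sulfide 11 (not isolated), via lithium alkoxide 12 (not isolated)
Conditions: n-BuLi, THF, −78 °C; then 10, DMPU, −78 → 0 °C; then KOtBu, 65 °C
Reagents that add atoms: none
Why: n-BuLi should remove the benzylic proton of 8, which is acidified by the arene and by sulfur and is far more acidic than any ring C–H (both positions beside fluorine are substituted, so neither ortho-lithiation at fluorine nor aryne formation is open), to give the α-thio benzyllithium 11. Carbanion 11 opens epoxide 10 by SN2 attack at the unsubstituted CH2, which forms C3–C4 and releases the tertiary lithium alkoxide 12; the closest known reaction type is the opening of terminal and 2,2-disubstituted epoxides by lithiated benzyl and allyl sulfides. After exchange to the more dissociated potassium alkoxide with KOtBu in THF/DMPU, the oxygen adds to the fluorine-bearing C8a and fluoride is expelled, which forms O1–C8a; the closest known reaction type is the base-mediated cyclisation of 3-(2-fluoroaryl)propanols to chromanes on rings without activating groups. The pyran ring closes in a six-membered addition–elimination at an sp2 carbon (6-exo-trig with respect to the C8a–C8 π bond), the three-carbon tether from C4a holding the alkoxide next to C8a. The C2 stereocentre is not made here: its C–O bond and its three C–C bonds are never broken, so the configuration of 10 is carried over unchanged and the descriptor stays R. C4 becomes a stereocentre without control and is allowed to form as both epimers, because it is flattened in step 8. The step needs attack at the epoxide CH2 and cyclisation through the tertiary oxygen only; the first is secured by the fully substituted nature of the other epoxide carbon, the second by the trityl ether, which cannot migrate to the alkoxide or be cleaved by the fluoride set free, as a silyl ether could. A sulfide and not a sulfone is carried at C4 so that the C4–H of 12 stays less acidic than the alkoxide and does not quench it.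

Step 6
Reactants: 13 (2R)-8-methoxy-2-methyl-6-(2-methyl-1,3-dioxolan-2-yl)-4-(phenylsulfanyl)-2-[(triphenylmethoxy)methyl]chromane
Product: 14 1-[(2R)-2-(hydroxymethyl)-8-methoxy-2-methyl-4-(phenylsulfanyl)chroman-6-yl]ethanone (both C4 epimers)
Conditions: HCl (2 M aq.), THF, 45 °C
Reagents that add atoms: water, O
Why: Acid-catalysed hydrolysis: the trityl ether ionises to the trityl cation, which water captures, and the dioxolane hydrolyses through its oxocarbenium ion. It is run on the saturated chromane, where C2–O1 is not allylic and the benzylic sulfide is not a leaving group, so the stereocentre is not at risk.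

Step 7
Reactants: 14 1-[(2R)-2-(hydroxymethyl)-8-methoxy-2-methyl-4-(phenylsulfanyl)chroman-6-yl]ethanone
Product: 15 1-[(2R)-2-(hydroxymethyl)-8-methoxy-2-methyl-4-(phenylsulfinyl)chroman-6-yl]ethanone (mixture at C4 and at sulfur)
Conditions: mCPBA (1.0 equiv), CH2Cl2, −78 → −40 °C
Reagents that add atoms: mCPBA (3-chloroperoxybenzoic acid), O=C(OO)c1cccc(Cl)c1
Why: Chemoselective oxidation of sulfide to sulfoxide with one equivalent of peracid at low temperature; sulfur is oxidised much faster than the aryl ketone undergoes Baeyer–Villiger oxidation, and the sulfoxide diastereomers are of no consequence.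

Step 8
Reactants: 15 1-[(2R)-2-(hydroxymethyl)-8-methoxy-2-methyl-4-(phenylsulfinyl)chroman-6-yl]ethanone
Product: 16 1-[(2R)-2-(hydroxymethyl)-8-methoxy-2-methyl-2H-chromen-6-yl]ethanone
Conditions: PhMe, NaHCO3 (solid), 100 °C, dark
Reagents that add atoms: none
Why: Thermal syn-elimination (Ei) of the sulfoxide: only C3 carries β-hydrogens and both C4 epimers have one syn to sulfur, so only the conjugated C3=C4 bond can form and the C4 stereocentre is erased. The temperature is kept moderate and light is excluded to avoid electrocyclic opening of the 2H-chromene.

Step 9
Reactants: 17 ferulic acid, (E)-3-(4-hydroxy-3-methoxyphenyl)prop-2-enoic acid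
Product: 18 (E)-3-(4-acetoxy-3-methoxyphenyl)prop-2-enoic acid
Conditions: Ac2O, pyridine, rt; then H2O
Reagents that add atoms: acetic anhydride, CC(=O)OC(C)=O
Why: O-Acetylation of the phenol, so that the acid can later be activated without acylating itself; any mixed anhydride is hydrolysed on aqueous work-up and the E alkene is untouched.

Step 10
Reactants: 16 1-[(2R)-2-(hydroxymethyl)-8-methoxy-2-methyl-2H-chromen-6-yl]ethanone; 18 (E)-3-(4-acetoxy-3-methoxyphenyl)prop-2-enoic acid
Product: 19 [(2R)-6-acetyl-8-methoxy-2-methyl-2H-chromen-2-yl]methyl (E)-3-(4-acetoxy-3-methoxyphenyl)prop-2-enoate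
Conditions: DCC, DMAP (cat.), CH2Cl2, 0 °C → rt
Reagents that add atoms: none
Why: Steglich esterification: the acylpyridinium ion formed from the O-acylisourea should acylate the neopentyl-type primary alcohol under neutral conditions that leave the chromene, the ketone and C2 alone.

Step 11
Reactants: 19 [(2R)-6-acetyl-8-methoxy-2-methyl-2H-chromen-2-yl]methyl (E)-3-(4-acetoxy-3-methoxyphenyl)prop-2-enoate
Product: 20 [(2R)-6-acetyl-8-methoxy-2-methyl-2H-chromen-2-yl]methyl (E)-3-(4-hydroxy-3-methoxyphenyl)prop-2-enoate (target, CNP0168033.1)
Conditions: pyrrolidine, CH2Cl2, 0 °C → rt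
Reagents that add atoms: none
Why: Chemoselective aminolysis of the aryl acetate: a phenyl ester is far more electrophilic than the alkyl cinnamate, so the secondary amine should remove only the acetyl group and leave the ester, the ketone and the E alkene unchanged.

## Compound list

1 | 1-(4-fluoro-3-methoxyphenyl)ethanone (4'-fluoro-3'-methoxyacetophenone) | CC(=O)c1ccc(F)c(OC)c1 | starting material
2 | 2-(4-fluoro-3-methoxyphenyl)-2-methyl-1,3-dioxolane | CC1(OCCO1)c1ccc(F)c(OC)c1 | intermediate
3 | [2-fluoro-3-methoxy-5-(2-methyl-1,3-dioxolan-2-yl)phenyl]lithium | [Li]c1cc(C2(C)OCCO2)cc(OC)c1F | intermediate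
4 | 2-fluoro-3-methoxy-5-(2-methyl-1,3-dioxolan-2-yl)benzaldehyde | O=Cc1cc(C2(C)OCCO2)cc(OC)c1F | intermediate
5 | [2-fluoro-3-methoxy-5-(2-methyl-1,3-dioxolan-2-yl)phenyl]methanol | OCc1cc(C2(C)OCCO2)cc(OC)c1F | intermediate
6 | thiophenol (benzenethiol) | Sc1ccccc1 | starting material
7 | 2-fluoro-3-methoxy-5-(2-methyl-1,3-dioxolan-2-yl)benzyl methanesulfonate | CS(=O)(=O)OCc1cc(C2(C)OCCO2)cc(OC)c1F | intermediate
8 | 2-[4-fluoro-3-methoxy-5-(phenylsulfanylmethyl)phenyl]-2-methyl-1,3-dioxolane | CC1(OCCO1)c1cc(OC)c(F)c(CSc2ccccc2)c1 | intermediate
9 | (S)-2-methylglycidol, (S)-(2-methyloxiran-2-yl)methanol | OC[C@@]1(C)CO1 | starting material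
10 | (R)-2-methyl-2-[(triphenylmethoxy)methyl]oxirane | C(c1ccccc1)(c1ccccc1)(c1ccccc1)OC[C@@]1(C)CO1 | intermediate
11 | lithio[2-fluoro-3-methoxy-5-(2-methyl-1,3-dioxolan-2-yl)phenyl](phenylsulfanyl)methane (α-lithiated 8) | [Li]C(Sc1ccccc1)c1cc(C2(C)OCCO2)cc(OC)c1F | intermediate
12 | lithium (2R)-4-[2-fluoro-3-methoxy-5-(2-methyl-1,3-dioxolan-2-yl)phenyl]-2-methyl-4-(phenylsulfanyl)-1-(triphenylmethoxy)butan-2-olate (C4 epimers) | C(c1ccccc1)(c1ccccc1)(c1ccccc1)OC[C@@](O[Li])(C)CC(Sc1ccccc1)c1cc(C2(C)OCCO2)cc(OC)c1F | intermediate
13 | (2R)-8-methoxy-2-methyl-6-(2-methyl-1,3-dioxolan-2-yl)-4-(phenylsulfanyl)-2-[(triphenylmethoxy)methyl]chromane (C4 epimers) | C(c1ccccc1)(c1ccccc1)(c1ccccc1)OC[C@@]1(C)CC(Sc2ccccc2)c2cc(C3(C)OCCO3)cc(OC)c2O1 | intermediate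
14 | 1-[(2R)-2-(hydroxymethyl)-8-methoxy-2-methyl-4-(phenylsulfanyl)chroman-6-yl]ethanone (C4 epimers) | OC[C@@]1(C)CC(Sc2ccccc2)c2cc(C(C)=O)cc(OC)c2O1 | intermediate
15 | 1-[(2R)-2-(hydroxymethyl)-8-methoxy-2-methyl-4-(phenylsulfinyl)chroman-6-yl]ethanone (mixture at C4 and S) | OC[C@@]1(C)CC(S(=O)c2ccccc2)c2cc(C(C)=O)cc(OC)c2O1 | intermediate
16 | 1-[(2R)-2-(hydroxymethyl)-8-methoxy-2-methyl-2H-chromen-6-yl]ethanone | OC[C@@]1(C)C=Cc2cc(C(C)=O)cc(OC)c2O1 | intermediate
17 | ferulic acid, (E)-3-(4-hydroxy-3-methoxyphenyl)prop-2-enoic acid | COc1cc(/C=C/C(=O)O)ccc1O | starting material
18 | (E)-3-(4-acetoxy-3-methoxyphenyl)prop-2-enoic acid | COc1cc(/C=C/C(=O)O)ccc1OC(C)=O | intermediate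
19 | [(2R)-6-acetyl-8-methoxy-2-methyl-2H-chromen-2-yl]methyl (E)-3-(4-acetoxy-3-methoxyphenyl)prop-2-enoate | COc1cc(/C=C/C(=O)OC[C@@]2(C)C=Cc3cc(C(C)=O)cc(OC)c3O2)ccc1OC(C)=O | intermediate
20 | [(2R)-6-acetyl-8-methoxy-2-methyl-2H-chromen-2-yl]methyl (E)-3-(4-hydroxy-3-methoxyphenyl)prop-2-enoate | COc1cc(/C=C/C(=O)OC[C@@]2(C)C=Cc3cc(C(C)=O)cc(OC)c3O2)ccc1O | target

## Step count and least certain steps

Total step count: 11. Longest linear sequence: 9 steps (steps 1, 2, 3, 5, 6, 7, 8, 10, 11, from 1 to 20).

**Step 5 (key step).**
- Most likely failure: slow displacement of fluoride. The ring carries no electron-withdrawing group para to fluorine (the ketal is electronically neutral and the ortho methoxy group is mildly deactivating), so prolonged heating may let the alkoxide be protonated or decompose before it closes. Incomplete opening of the hindered epoxide by the stabilised carbanion is the second possibility.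
- Fallback: separate the two events and activate the ring. From 8 and 10, the lithiation and epoxide opening are run as before and quenched cold with aqueous NH4Cl to give the ring-opened tertiary alcohol F1. Aqueous HCl in THF removes the dioxolane and the trityl group and gives the keto diol F2. The primary hydroxyl is tritylated again (TrCl, pyridine, DMAP) to give the keto alcohol F3. Fluorine is now para to an acetyl group, and Cs2CO3 in DMSO at 60 °C should close the ring by a classical activated aromatic substitution to the chromanyl ketone F4. Detritylation with aqueous HCl in THF returns to the route at 14.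

**Step 2.**
- Most likely failure: loss of regiocontrol in the lithiation, by competing coordination-controlled deprotonation between the methoxy group and the ketal-bearing carbon, and elimination of LiF to an aryne if the temperature rises.
- Fallback: replace lithiation by sterically controlled C–H borylation. From 2, [Ir(cod)OMe]2 with 4,4'-di-tert-butyl-2,2'-bipyridine and B2pin2 should borylate the only ring C–H that is not next to a large group, the one beside fluorine, to give the aryl boronate F5. Matteson homologation (BrCH2Cl, n-BuLi, THF, −78 °C → rt) gives the benzyl boronate F6, and oxidation with NaBO3·4H2O in THF/H2O returns to the route at 5.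

**Step 8.**
- Most likely failure: incomplete elimination at a temperature low enough to spare the product, or erosion of the C2 configuration by thermal or photochemical 6π opening of the 2H-chromene to the ortho-quinone methide and reclosure. Acid-promoted side reactions caused by the sulfenic acid are a further possibility.
- Fallback: eliminate at room temperature through a sulfonium salt. From 13, S-methylation with MeOTf in CH2Cl2 (hindered pyridine buffer) gives the sulfonium triflate F7. DBU at room temperature effects E2 loss of methyl phenyl sulfide to give the protected chromene F8. Brief treatment with dilute aqueous HCl in THF removes the trityl and dioxolane groups and returns to the route at 16. The hydroxyl is kept protected here so that it cannot displace the sulfonium group across the ring.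

**Step 10 (and step 11).**
- Most likely failure: slow acylation of the neopentyl-type alcohol, with DMAP-mediated transfer of the acetyl group from the aryl acetate to the alcohol as a competing path. In step 11, aminolysis or conjugate addition at the cinnamate could compete with deacetylation.
- Fallback: build the cinnamate on the alcohol and use no phenol protecting group. From 16, heating with Meldrum's acid in PhMe at 90 °C gives the malonic half ester F9. Knoevenagel–Doebner condensation of F9 with vanillin (pyridine, piperidine cat., 50 °C) proceeds with loss of CO2 and should give the E ester with the phenol free, returning to the route at 20 and bypassing steps 9 and 11.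

## Further compounds

F1 | step 5 | (2R)-4-[2-fluoro-3-methoxy-5-(2-methyl-1,3-dioxolan-2-yl)phenyl]-2-methyl-4-(phenylsulfanyl)-1-(triphenylmethoxy)butan-2-ol (C4 epimers) | C(c1ccccc1)(c1ccccc1)(c1ccccc1)OC[C@@](O)(C)CC(Sc1ccccc1)c1cc(C2(C)OCCO2)cc(OC)c1F
F2 | step 5 | 1-{3-[(3R)-3,4-dihydroxy-3-methyl-1-(phenylsulfanyl)butyl]-4-fluoro-5-methoxyphenyl}ethanone | OC[C@@](O)(C)CC(Sc1ccccc1)c1cc(C(C)=O)cc(OC)c1F
F3 | step 5 | 1-{4-fluoro-3-[(3R)-3-hydroxy-3-methyl-1-(phenylsulfanyl)-4-(triphenylmethoxy)butyl]-5-methoxyphenyl}ethanone | C(c1ccccc1)(c1ccccc1)(c1ccccc1)OC[C@@](O)(C)CC(Sc1ccccc1)c1cc(C(C)=O)cc(OC)c1F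
F4 | step 5 | 1-[(2R)-8-methoxy-2-methyl-4-(phenylsulfanyl)-2-[(triphenylmethoxy)methyl]chroman-6-yl]ethanone | C(c1ccccc1)(c1ccccc1)(c1ccccc1)OC[C@@]1(C)CC(Sc2ccccc2)c2cc(C(C)=O)cc(OC)c2O1
F5 | step 2 | 2-[4-fluoro-3-methoxy-5-(4,4,5,5-tetramethyl-1,3,2-dioxaborolan-2-yl)phenyl]-2-methyl-1,3-dioxolane | CC1(OCCO1)c1cc(OC)c(F)c(B2OC(C)(C)C(C)(C)O2)c1
F6 | step 2 | 2-{4-fluoro-3-methoxy-5-[(4,4,5,5-tetramethyl-1,3,2-dioxaborolan-2-yl)methyl]phenyl}-2-methyl-1,3-dioxolane | CC1(OCCO1)c1cc(OC)c(F)c(CB2OC(C)(C)C(C)(C)O2)c1
F7 | step 8 | [(2R)-8-methoxy-2-methyl-6-(2-methyl-1,3-dioxolan-2-yl)-2-[(triphenylmethoxy)methyl]chroman-4-yl](methyl)(phenyl)sulfonium trifluoromethanesulfonate | C(c1ccccc1)(c1ccccc1)(c1ccccc1)OC[C@@]1(C)CC([S+](C)c2ccccc2)c2cc(C3(C)OCCO3)cc(OC)c2O1.[O-]S(=O)(=O)C(F)(F)F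
F8 | step 8 | (2R)-8-methoxy-2-methyl-6-(2-methyl-1,3-dioxolan-2-yl)-2-[(triphenylmethoxy)methyl]-2H-chromene | C(c1ccccc1)(c1ccccc1)(c1ccccc1)OC[C@@]1(C)C=Cc2cc(C3(C)OCCO3)cc(OC)c2O1
F9 | step 10 | 3-{[(2R)-6-acetyl-8-methoxy-2-methyl-2H-chromen-2-yl]methoxy}-3-oxopropanoic acid | OC(=O)CC(=O)OC[C@@]1(C)C=Cc2cc(C(C)=O)cc(OC)c2O1
A1 | alternative 1 | (R)-1-[8-(benzyldimethylsilyl)-2-(tert-butyldimethylsilyloxymethyl)-2-methyl-2H-chromen-6-yl]ethanone | CC(C)(C)[Si](C)(C)OC[C@@]1(C)C=Cc2cc(C(C)=O)cc([Si](C)(C)Cc3ccccc3)c2O1
A2 | alternative 2 | 2,2-diethyl-1,2-oxasilolane fused across C2–C3 of 8-methoxy-2-methyl-6-(2-methyl-1,3-dioxolan-2-yl)chromane (Si–CH2 on C2, O on C3) | C1[C@@]2(C)[C@H](O[Si]1(CC)CC)Cc3cc(C4(C)OCCO4)cc(OC)c3O2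
A3 | alternative 3 | (R)-6-acetyl-2-(tert-butyldimethylsilyloxymethyl)-8-methoxy-2-methyl-2H-chromene-3-carbaldehyde | CC(C)(C)[Si](C)(C)OC[C@@]1(C)C(C=O)=Cc2cc(C(C)=O)cc(OC)c2O1
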